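The route rests on cutting C4–C4a and C2–C1' of the flavone. Ring A (C4a–C8a; oxygens at C8a, C7, C6) and ring B (C1'–C6'; oxygens at C2', C4', C5') are the same 2,4,5-trioxygenated phenyl group, attached to the two ends of the C2–C3–C4 chain that carries the 3-methoxyl. The key step exploits this latent twofold symmetry: one methoxymalonyl unit acylates two molecules of a single arene and gives the complete carbon skeleton as a symmetric 1,3-diaryl-2-methoxy-1,3-dione in one operation. The arene is 2,4-dimethoxyphenyl tosylate; the sulfonate, unlike an acid-labile ether, survives the Lewis acids of this step and of the ether cleavage that follows.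

Key step: step 5

Remark: the target is achiral, "tosyl" means 4-methylbenzenesulfonyl, and 2,4-dimethoxybenzaldehyde and dimethyl 2-methoxymalonate are taken as the purchased materials.

Step 1
Reactants: 1 2,4-dimethoxybenzaldehyde
Product: 3 2,4-dimethoxyphenol, via 2,4-dimethoxyphenyl formate 2 (not isolated)
Conditions: 30% H2O2, H2SO4 (cat.), MeOH, rt
Reagents that add atoms: hydrogen peroxide, OO
Why: Acid-catalysed Dakin oxidation, in which the electron-rich aryl group shifts from carbon to oxygen in the peroxide adduct (Baeyer–Villiger-type migration) and the formate 2 is methanolysed in the same pot, a sequence that is dependable for ortho- and para-alkoxybenzaldehydes.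

Step 2
Reactants: 3 2,4-dimethoxyphenol
Product: 4 2,4-dimethoxyphenyl 4-methylbenzenesulfonate
Conditions: TsCl, Et3N, DMAP (cat.), CH2Cl2, 0 °C → rt
Reagents that add atoms: 4-methylbenzenesulfonyl chloride, Cc1ccc(cc1)S(Cl)(=O)=O
Why: O-Sulfonylation of a phenol (substitution at sulfur under DMAP catalysis) installs a group that is inert to AlCl3, BCl3 and hot acid, keeps the two later free hydroxyls distinguishable from the one that must be methylated, and is removed at the end by hydroxide.

Step 3
Reactants: 5 dimethyl 2-methoxymalonate
Product: 6 2-methoxymalonic acid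
Conditions: NaOH, H2O/MeOH, rt; then conc. HCl, 0 °C, EtOAc extraction, drying below 30 °C
Reagents that add atoms: sodium hydroxide, [Na+].[OH-]
Why: Saponification of an unhindered dimethyl malonate (acyl–oxygen cleavage by hydroxide), with cold acidification and cold isolation so that the malonic acid should not decarboxylate.

Step 4
Reactants: 6 2-methoxymalonic acid
Product: 7 2-methoxymalonyl dichloride
Conditions: (COCl)2, DMF (cat.), CH2Cl2, 0 °C → rt; evaporate, use crude at once
Reagents that add atoms: oxalyl chloride, ClC(=O)C(Cl)=O
Why: Acid chloride formation through the chloroiminium salt generated from DMF and oxalyl chloride, a mild base-free method that should leave the acidic C2–H in place and gives only gaseous by-products.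

Step 5
Reactants: 4 2,4-dimethoxyphenyl 4-methylbenzenesulfonate (two molecules react); 7 2-methoxymalonyl dichloride
Product: 9 1,3-bis[2,4-dimethoxy-5-(tosyloxy)phenyl]-2-methoxypropane-1,3-dione, via ketoacyl chloride 8 (not isolated)
Conditions: 4 (2.4 equiv), AlCl3 (3 equiv), CH2Cl2, 0 °C; 7 added slowly, → rt; ice/1 M HCl quench
Reagents that add atoms: none
Why: Twofold Friedel–Crafts acylation: AlCl3 ionises one C–Cl bond of 7, the acylium attacks C5 of 4 to give ketoacyl chloride 8, and the second acyl chloride of 8 (as acylium or, after loss of HCl, as acylketene) acylates another molecule of 4 at the same carbon, forming C4–C4a and C2–C1' of the later flavone. The closest known reaction type is the double acylation of activated arenes by malonyl dichlorides to 1,3-diaryl-1,3-diones. No ring is closed and no stereocentre arises, because C2 of the dione carries two identical aroyl groups. Only site selectivity on the arene is needed, and the substrate secures it: C5 is para to the 2-methoxyl and ortho to the 4-methoxyl, whereas C3 is crowded between two methoxyls and C6 is meta to both and adjacent to the electron-poor sulfonyloxy group. Excess arene, slow addition of 7 and low temperature favour the second intermolecular acylation over closure of 8 onto its own ortho methoxyl, and the tosylate is neither cleaved nor transferred by the Lewis acid. Loss of an ortho methyl group to AlCl3 would do no harm, since step 6 removes both on purpose.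

Step 6
Reactants: 9 1,3-bis[2,4-dimethoxy-5-(tosyloxy)phenyl]-2-methoxypropane-1,3-dione
Product: 11 2'-hydroxy-3,7,4'-trimethoxy-6,5'-bis(tosyloxy)flavone, via bis(2-hydroxyaryl) dione 10 (not isolated)
Conditions: BCl3 (5 equiv), CH2Cl2, −78 → 0 °C; MeOH quench, evaporate; then AcOH, H2SO4 (cat.), 90 °C
Reagents that add atoms: none
Why: Chelation-directed ether cleavage followed by acid cyclodehydration: BCl3 held between each ketone oxygen and its ortho methoxyl delivers chloride to that methyl group only, sparing the para methoxyls and the sulfonates, and hot acid then closes O1–C2 by 6-exo-trig addition of one phenol to the remote carbonyl and loss of water (the final stage of a Baker–Venkataraman flavone synthesis), either phenol giving the same chromone because the dione is symmetric.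

Step 7
Reactants: 11 2'-hydroxy-3,7,4'-trimethoxy-6,5'-bis(tosyloxy)flavone
Product: 12 3,7,2',4'-tetramethoxy-6,5'-bis(tosyloxy)flavone
Conditions: MeI, K2CO3, acetone, 50 °C
Reagents that add atoms: iodomethane, CI
Why: Williamson ether synthesis (SN2 of the 2'-phenoxide on iodomethane): the 2'-hydroxyl is the only free phenol because the 6- and 5'-oxygens are held as sulfonates, and any 3-hydroxyl created by stray cleavage in step 6 would be methylated back at the same time.

Step 8
Reactants: 12 3,7,2',4'-tetramethoxy-6,5'-bis(tosyloxy)flavone
Product: 13 6,5'-dihydroxy-3,7,2',4'-tetramethoxyflavone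
Conditions: KOH, THF/MeOH/H2O, 50 °C, argon; then 1 M HCl
Reagents that add atoms: none
Why: Alkaline hydrolysis of aryl sulfonates, hydroxide attacking sulfur with S–O cleavage, should free the 6- and 5'-phenols while the four methyl ethers stay inert, a deprotection long used for partially methylated flavones; acidification returns the neutral phenol and recloses any pyranone opened reversibly by base.

Compound list
1 | 2,4-dimethoxybenzaldehyde | COc1ccc(C=O)c(OC)c1 | starting material
2 | 2,4-dimethoxyphenyl formate | COc1ccc(OC=O)c(OC)c1 | intermediate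
3 | 2,4-dimethoxyphenol | COc1ccc(O)c(OC)c1 | intermediate
4 | 2,4-dimethoxyphenyl 4-methylbenzenesulfonate | COc1ccc(OS(=O)(=O)c2ccc(C)cc2)c(OC)c1 | intermediate
5 | dimethyl 2-methoxymalonate | COC(C(=O)OC)C(=O)OC | starting material
6 | 2-methoxymalonic acid | COC(C(=O)O)C(=O)O | intermediate
7 | 2-methoxymalonyl dichloride | COC(C(Cl)=O)C(Cl)=O | intermediate
8 | 3-[2,4-dimethoxy-5-(tosyloxy)phenyl]-2-methoxy-3-oxopropanoyl chloride (racemic, transient) | COC(C(Cl)=O)C(=O)c1cc(OS(=O)(=O)c2ccc(C)cc2)c(OC)cc1OC | intermediate
9 | 1,3-bis[2,4-dimethoxy-5-(tosyloxy)phenyl]-2-methoxypropane-1,3-dione | COC(C(=O)c1cc(OS(=O)(=O)c2ccc(C)cc2)c(OC)cc1OC)C(=O)c1cc(OS(=O)(=O)c2ccc(C)cc2)c(OC)cc1OC | intermediate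
10 | 1,3-bis[2-hydroxy-4-methoxy-5-(tosyloxy)phenyl]-2-methoxypropane-1,3-dione | COC(C(=O)c1cc(OS(=O)(=O)c2ccc(C)cc2)c(OC)cc1O)C(=O)c1cc(OS(=O)(=O)c2ccc(C)cc2)c(OC)cc1O | intermediate
11 | 2'-hydroxy-3,7,4'-trimethoxy-6,5'-bis(tosyloxy)flavone | COc1cc(O)c(-c2oc3cc(OC)c(OS(=O)(=O)c4ccc(C)cc4)cc3c(=O)c2OC)cc1OS(=O)(=O)c1ccc(C)cc1 | intermediate
12 | 3,7,2',4'-tetramethoxy-6,5'-bis(tosyloxy)flavone | COc1cc(OC)c(-c2oc3cc(OC)c(OS(=O)(=O)c4ccc(C)cc4)cc3c(=O)c2OC)cc1OS(=O)(=O)c1ccc(C)cc1 | intermediate
13 | 6,5'-dihydroxy-3,7,2',4'-tetramethoxyflavone | COc1cc(OC)c(-c2oc3cc(OC)c(O)cc3c(=O)c2OC)cc1O | target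

Total step count: 8. Longest linear sequence: 6 steps (steps 1, 2, 5, 6, 7, 8; the malonate branch through steps 3 and 4 is equally long).

Steps most likely to fail

Step 5. After the first carbon–carbon bond has formed, the ketoacyl chloride may be intercepted before a second arene arrives, either by O-acylation through its own ortho methoxyl (lactonisation with loss of the methyl group) or by decay through the acylketene. The fallback forms the two aryl–carbon bonds one at a time, setting out from 4 and coming back at 9. Friedel–Crafts acylation of 4 with methoxyacetyl chloride (AlCl3, CH2Cl2, 0 °C) should give 1-[2,4-dimethoxy-5-(tosyloxy)phenyl]-2-methoxyethan-1-one F1. Rieche formylation of a second portion of 4 (Cl2CHOMe, TiCl4, CH2Cl2, 0 °C; aqueous work-up) should give 2,4-dimethoxy-5-(tosyloxy)benzaldehyde F2. The lithium enolate of F1 (LiN(SiMe3)2, THF, −78 °C) should add to F2 to give the aldol 3-hydroxy-2-methoxy-1,3-bis[2,4-dimethoxy-5-(tosyloxy)phenyl]propan-1-one F3 as a diastereomer mixture. Dess–Martin periodinane should oxidise F3 to 9, which removes both stereocentres.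

Step 4. During chlorination and concentration the diacid may decarboxylate, or the dichloride may lose HCl to a chlorocarbonyl ketene that oligomerises. The fallback avoids the methoxylated dichloride and brings the methoxyl in afterwards, setting out from 4 and coming back at 9. Commercial malonyl dichloride and 4 under the conditions of step 5 should give 1,3-bis[2,4-dimethoxy-5-(tosyloxy)phenyl]propane-1,3-dione F4. Diazo transfer (4-acetamidobenzenesulfonyl azide, Et3N, MeCN) should give 2-diazo-1,3-bis[2,4-dimethoxy-5-(tosyloxy)phenyl]propane-1,3-dione F5. O–H insertion of the carbenoid derived from F5 into methanol, catalysed by Rh2(OAc)4, should give 9.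

Step 6. Ether cleavage may stop short if BCl3 is sequestered as a boron diketonate, or it may also take the aliphatic 2-methoxyl, and ring closure may then be incomplete. The route already tolerates part of this: mono-cleaved dione closes directly to 12, and a 3-hydroxyl is methylated back in step 7. The fallback is a Brønsted-acid cyclodemethylation, setting out from 9 and coming back at 12. Warming 9 with HBr in AcOH should let one ortho methoxyl oxygen add to the protonated remote carbonyl. The resulting methyloxonium ion would lose its methyl group to bromide and the hemiketal would lose water, so only one methyl ether is spent and the 2'-methoxyl is kept. Steps 6 and 7 are bypassed and no new compound arises (F0).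

Further compounds
F1 | step 5 | 1-[2,4-dimethoxy-5-(tosyloxy)phenyl]-2-methoxyethan-1-one | COCC(=O)c1cc(OS(=O)(=O)c2ccc(C)cc2)c(OC)cc1OC
F2 | step 5 | 2,4-dimethoxy-5-(tosyloxy)benzaldehyde | O=Cc1cc(OS(=O)(=O)c2ccc(C)cc2)c(OC)cc1OC
F3 | step 5 | 3-hydroxy-2-methoxy-1,3-bis[2,4-dimethoxy-5-(tosyloxy)phenyl]propan-1-one (diastereomer mixture, racemic) | COC(C(O)c1cc(OS(=O)(=O)c2ccc(C)cc2)c(OC)cc1OC)C(=O)c1cc(OS(=O)(=O)c2ccc(C)cc2)c(OC)cc1OC
F4 | step 4 | 1,3-bis[2,4-dimethoxy-5-(tosyloxy)phenyl]propane-1,3-dione | O=C(CC(=O)c1cc(OS(=O)(=O)c2ccc(C)cc2)c(OC)cc1OC)c1cc(OS(=O)(=O)c2ccc(C)cc2)c(OC)cc1OC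
F5 | step 4 | 2-diazo-1,3-bis[2,4-dimethoxy-5-(tosyloxy)phenyl]propane-1,3-dione | [N-]=[N+]=C(C(=O)c1cc(OS(=O)(=O)c2ccc(C)cc2)c(OC)cc1OC)C(=O)c1cc(OS(=O)(=O)c2ccc(C)cc2)c(OC)cc1OC
F0 | step 6 | none | none
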